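**Strategy.** Ring A (C1–C5, C10) is opened by a retro-[4+2]: C1=C10 becomes the dienophile of an isopropenyl ketone (C9=O) and C2=C3–C4=C5 a diene. Because the four-carbon chain C6–C9 links C5 to C10, one intramolecular Diels–Alder reaction of an acyclic trienone closes rings A and B together and sets the trans fusion (C5–H, quaternary C10–CH3), steered by a C6 silyloxy centre that feels A(1,3) strain from the C4 methyl. Afterwards the C3=C4 alkene accepts the second C4 methyl, the C9 ketone becomes the C8=C9 triflate that receives the side chain, and a C6 ketone guides C7 hydroxylation and its own reduction to the 6β-alcohol.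

Key step: step 8

Remark: labdane numbering (C1–C20) is used for all carbocyclic intermediates; α is the face opposite the C10 methyl. The C8 methyl centre of 2–12 is erased when the C8=C9 enol triflate forms.

Step 1
Reactants: 1 (S)-5-[(trityloxy)methyl]dihydrofuran-2(3H)-one
Product: 2 (3R,5S)-3-methyl-5-[(trityloxy)methyl]dihydrofuran-2(3H)-one
Conditions: LDA, THF, −78 °C; MeI, −78 → −40 °C
Reagents that add atoms: iodomethane, CI
Why: Enolate alkylation of the lithium lactone enolate should occur anti to the bulky trityloxymethyl group, giving the 3,5-trans lactone (C8 set by 1,3-induction from C6).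

Step 2
Reactants: 2 (3R,5S)-3-methyl-5-[(trityloxy)methyl]dihydrofuran-2(3H)-one
Product: 3 (3R,5S)-5-(hydroxymethyl)-3-methyldihydrofuran-2(3H)-one
Conditions: 80% aq. AcOH, 50 °C
Reagents that add atoms: none
Why: Acid-catalysed solvolysis of the trityl ether (SN1 at the trityl carbon) should free the primary alcohol without opening the γ-lactone.

Step 3
Reactants: 3 (3R,5S)-5-(hydroxymethyl)-3-methyldihydrofuran-2(3H)-one
Product: 5 (E)-2-methyl-3-[(2S,4R)-4-methyl-5-oxotetrahydrofuran-2-yl]prop-2-enal, via lactone aldehyde 4 (not isolated)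
Conditions: Dess–Martin periodinane, CH2Cl2, 0 °C → rt; then Ph3P=C(CH3)CHO, rt → 40 °C
Reagents that add atoms: 2-(triphenylphosphoranylidene)propanal, CC(C=O)=P(c1ccccc1)(c1ccccc1)c1ccccc1
Why: Dess–Martin oxidation followed in the same flask by an E-selective Wittig reaction of the stabilised formyl ylide should place the lactone carbon cis to the C4 methyl, as the diene geometry requires.

Step 4
Reactants: 5 (E)-2-methyl-3-[(2S,4R)-4-methyl-5-oxotetrahydrofuran-2-yl]prop-2-enal
Product: 6 (3R,5S)-3-methyl-5-[(1E)-2-methylbuta-1,3-dien-1-yl]dihydrofuran-2(3H)-one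
Conditions: Ph3PCH3Br, KHMDS, THF, 0 °C; then 5, −78 → 0 °C
Reagents that add atoms: methyltriphenylphosphonium bromide, C[P+](c1ccccc1)(c1ccccc1)c1ccccc1.[Br-]
Why: Wittig methylenation should take place at the enal carbonyl, which is far more electrophilic than the lactone, and completes the (E)-2-methylbuta-1,3-dienyl unit.

Step 5
Reactants: 6 (3R,5S)-3-methyl-5-[(1E)-2-methylbuta-1,3-dien-1-yl]dihydrofuran-2(3H)-one
Product: 7 (2R,4S,5E)-4-hydroxy-N-methoxy-N,2,6-trimethylocta-5,7-dienamide
Conditions: MeNH(OMe)·HCl, i-PrMgCl, THF, −20 → 0 °C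
Reagents that add atoms: N,O-dimethylhydroxylamine hydrochloride, CNOC.Cl
Why: Weinreb amide formation by aminolysis of the lactone with the magnesium amide opens the ring at the acyl C–O bond, so the C6 carbinol centre is not touched.

Step 6
Reactants: 7 (2R,4S,5E)-4-hydroxy-N-methoxy-N,2,6-trimethylocta-5,7-dienamide
Product: 8 (2R,4S,5E)-4-[(tert-butyldimethylsilyl)oxy]-N-methoxy-N,2,6-trimethylocta-5,7-dienamide
Conditions: TBSCl, imidazole, DMF, rt
Reagents that add atoms: tert-butyldimethylsilyl chloride, CC(C)(C)[Si](C)(C)Cl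
Why: Silyl ether formation under basic conditions blocks relactonisation and installs the bulky C6 substituent that later steers the cycloaddition.

Step 7
Reactants: 8 (2R,4S,5E)-4-[(tert-butyldimethylsilyl)oxy]-N-methoxy-N,2,6-trimethylocta-5,7-dienamide
Product: 9 (4R,6S,7E)-6-[(tert-butyldimethylsilyl)oxy]-2,4,8-trimethyldeca-1,7,9-trien-3-one
Conditions: isopropenylmagnesium bromide, THF, 0 °C; aq. NH4Cl
Reagents that add atoms: isopropenylmagnesium bromide, CC(=C)[Mg]Br
Why: Weinreb ketone synthesis: the chelated tetrahedral intermediate should stop at mono-addition and release the isopropenyl ketone (the activated dienophile) on work-up.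

Step 8
Reactants: 9 (4R,6S,7E)-6-[(tert-butyldimethylsilyl)oxy]-2,4,8-trimethyldeca-1,7,9-trien-3-one
Product: 10 (2R,4S,4aS,8aS)-4-[(tert-butyldimethylsilyl)oxy]-2,5,8a-trimethyl-3,4,4a,7,8,8a-hexahydronaphthalen-1(2H)-one (labdane numbering: 9-oxo, Δ3, 5α-H, 10β-CH3, 6α-OTBS, 8α-CH3)
Conditions: PhMe (0.02 M), BHT (cat.), 110 °C
Reagents that add atoms: none
Why: Thermal, concerted but asynchronous intramolecular [4+2] cycloaddition (type 1 IMDA of a 2-methyl-1,7,9-decatrien-3-one): the C9 carbonyl lowers the LUMO of the C1=C10 isopropenyl dienophile, which adds across C2 and C5 of the (E)-diene and forms C1–C2 and C5–C10 together. Ring A is closed as a cyclohexene by the cycloaddition itself, and ring B by the C5–C10 bond through the four-atom tether C6–C9 (fused bicyclo[4.4.0], chair-like tether). C5: A(1,3) strain between the C4 methyl and C6 should hold C6–H in the diene plane, so the tether reaches the diene face anti to the OTBS group. C10: with that rotamer fixed, only the exo-tether arrangement (carbonyl exo, C10 methyl endo) allows a chair-like ring B with 6-OTBS and 8-CH3 equatorial, which gives the trans fusion (C10–CH3 anti to C5–H), whereas the cis mode would need a boat. The step needs trans over cis fusion and one diene face; both should be secured by the (6S) centre acting with the C4 methyl, and the regiochemistry is fixed by the tether.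

Step 9
Reactants: 10 (2R,4S,4aS,8aS)-4-[(tert-butyldimethylsilyl)oxy]-2,5,8a-trimethyl-3,4,4a,7,8,8a-hexahydronaphthalen-1(2H)-one
Product: 12 (2R,4S,4aS,8aS)-4-[(tert-butyldimethylsilyl)oxy]-2,5,5,8a-tetramethyloctahydronaphthalen-1(2H)-one, via alkyl sulfonylhydrazide 11 (not isolated)
Conditions: octane-1-sulfonohydrazide, 37% aq. CH2O, Fe(acac)3 (cat.), PhSiH3, THF/MeOH, rt; then MeOH, 60 °C
Reagents that add atoms: formaldehyde, C=O
Why: Mukaiyama-type MHAT hydromethylation: the iron hydride should transfer H• to C3, the tertiary C4 radical adds to the carbon of the formaldehyde sulfonylhydrazone, and the hydrazide loses sulfinate and N2 on warming, so C4 carries two methyl groups (no new stereocentre).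

Step 10
Reactants: 12 (2R,4S,4aS,8aS)-4-[(tert-butyldimethylsilyl)oxy]-2,5,5,8a-tetramethyloctahydronaphthalen-1(2H)-one
Product: 13 (4S,4aS,8aS)-4-[(tert-butyldimethylsilyl)oxy]-2,5,5,8a-tetramethyl-3,4,4a,5,6,7,8,8a-octahydronaphthalen-1-yl trifluoromethanesulfonate
Conditions: KHMDS, THF, −78 → −20 °C; PhNTf2, −78 °C → rt
Reagents that add atoms: N-phenylbis(trifluoromethanesulfonimide), O=S(=O)(N(c1ccccc1)S(=O)(=O)C(F)(F)F)C(F)(F)F
Why: Enol triflate formation: the ketone can enolise only towards C8 because C10 is quaternary, and O-sulfonylation of the potassium enolate should give the tetrasubstituted C8=C9 triflate.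

Step 11
Reactants: 13 (4S,4aS,8aS)-4-[(tert-butyldimethylsilyl)oxy]-2,5,5,8a-tetramethyl-3,4,4a,5,6,7,8,8a-octahydronaphthalen-1-yl trifluoromethanesulfonate
Product: 14 (4S,4aS,8aS)-4-hydroxy-2,5,5,8a-tetramethyl-3,4,4a,5,6,7,8,8a-octahydronaphthalen-1-yl trifluoromethanesulfonate
Conditions: 48% aq. HF, MeCN, rt
Reagents that add atoms: none
Why: Fluoride-mediated desilylation under acidic conditions leaves the enol triflate intact and frees the C6 hydroxyl before the side chain brings in a second silyl ether.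

Step 12
Reactants: 15 (E)-3-methylpent-2-en-4-yn-1-ol
Product: 16 (E)-tert-butyldimethyl[(3-methylpent-2-en-4-yn-1-yl)oxy]silane
Conditions: TBSCl, imidazole, CH2Cl2, rt
Reagents that add atoms: tert-butyldimethylsilyl chloride, CC(C)(C)[Si](C)(C)Cl
Why: Standard silyl ether formation protects the primary allylic alcohol that becomes C15–OH.

Step 13
Reactants: 16 (E)-tert-butyldimethyl[(3-methylpent-2-en-4-yn-1-yl)oxy]silane
Product: 17 (E)-tert-butyldimethyl[(3-methylpenta-2,4-dien-1-yl)oxy]silane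
Conditions: H2 (1 atm), Lindlar catalyst, quinoline, hexane, rt
Reagents that add atoms: none
Why: Lindlar semihydrogenation should stop at the vinyl group and leave the trisubstituted E-alkene (C13=C14) unchanged.

Step 14
Reactants: 14 (4S,4aS,8aS)-4-hydroxy-2,5,5,8a-tetramethyl-3,4,4a,5,6,7,8,8a-octahydronaphthalen-1-yl trifluoromethanesulfonate; 17 (E)-tert-butyldimethyl[(3-methylpenta-2,4-dien-1-yl)oxy]silane
Product: 19 (5S,6S,10S,13E)-15-[(tert-butyldimethylsilyl)oxy]labda-8,13-dien-6-ol (6α-OH), via B-alkyl-9-BBN 18 (not isolated)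
Conditions: 17, 9-BBN, THF, 0 °C → rt; then 14, PdCl2(dppf) (cat.), AsPh3 (cat.), Cs2CO3, DMF/THF/H2O, rt → 50 °C
Reagents that add atoms: none
Why: 9-BBN should hydroborate only the terminal vinyl group (anti-Markovnikov), and B-alkyl Suzuki–Miyaura coupling with the enol triflate forms C9–C11 with retention of both alkene geometries while tolerating the free alcohol.

Step 15
Reactants: 19 (5S,6S,10S,13E)-15-[(tert-butyldimethylsilyl)oxy]labda-8,13-dien-6-ol
Product: 20 (5S,10S,13E)-15-[(tert-butyldimethylsilyl)oxy]labda-8,13-dien-6-one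
Conditions: Dess–Martin periodinane, CH2Cl2, 0 °C → rt
Reagents that add atoms: none
Why: Dess–Martin oxidation under near-neutral conditions should give the β,γ-unsaturated C6 ketone without moving the C8=C9 bond; the trans ring fusion is kept and is also the thermodynamic one at the now epimerisable C5.

Step 16
Reactants: 20 (5S,10S,13E)-15-[(tert-butyldimethylsilyl)oxy]labda-8,13-dien-6-one
Product: 21 (5S,7S,10S,13E)-15-[(tert-butyldimethylsilyl)oxy]-7-hydroxylabda-8,13-dien-6-one (7α-OH)
Conditions: KHMDS, THF, −78 °C; 2-(phenylsulfonyl)-3-phenyloxaziridine, −78 °C; aq. NH4Cl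
Reagents that add atoms: 2-(phenylsulfonyl)-3-phenyloxaziridine (Davis oxaziridine), O=S(=O)(c1ccccc1)N1OC1c1ccccc1
Why: Davis hydroxylation of the extended potassium enolate (deprotonation at the doubly activated C7) should occur at the α-carbon and from the α-face, opposite the axial C10 and C4β methyl groups, which sets C7.

Step 17
Reactants: 21 (5S,7S,10S,13E)-15-[(tert-butyldimethylsilyl)oxy]-7-hydroxylabda-8,13-dien-6-one
Product: 22 (5S,7S,10S,13E)-15-[(tert-butyldimethylsilyl)oxy]-7-[(triethylsilyl)oxy]labda-8,13-dien-6-one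
Conditions: TESOTf, 2,6-lutidine, CH2Cl2, −78 °C
Reagents that add atoms: triethylsilyl trifluoromethanesulfonate, CC[Si](CC)(CC)OS(=O)(=O)C(F)(F)F
Why: Silyl ether formation masks the accessible C7 hydroxyl so that only O6 can be acylated later, and it stops α-ketol isomerisation.

Step 18
Reactants: 22 (5S,7S,10S,13E)-15-[(tert-butyldimethylsilyl)oxy]-7-[(triethylsilyl)oxy]labda-8,13-dien-6-one
Product: 23 (5S,6S,7S,10S,13E)-15-[(tert-butyldimethylsilyl)oxy]-7-[(triethylsilyl)oxy]labda-8,13-dien-6-ol (6β-OH)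
Conditions: LiAlH4, Et2O, −78 → 0 °C
Reagents that add atoms: none
Why: Substrate-controlled hydride reduction: the β-face of C6 is blocked by the syn-axial C4β and C10 methyl groups, so hydride should enter from the α-face and give the axial 6β-alcohol.

Step 19
Reactants: 23 (5S,6S,7S,10S,13E)-15-[(tert-butyldimethylsilyl)oxy]-7-[(triethylsilyl)oxy]labda-8,13-dien-6-ol
Product: 24 (5S,6S,7S,10S,13E)-15-[(tert-butyldimethylsilyl)oxy]-7-[(triethylsilyl)oxy]labda-8,13-dien-6-yl 3-methylbutanoate
Conditions: isovaleryl chloride, DMAP (cat.), pyridine, CH2Cl2, 0 → 40 °C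
Reagents that add atoms: 3-methylbutanoyl chloride (isovaleryl chloride), CC(C)CC(Cl)=O
Why: DMAP-catalysed acylation through the N-acylpyridinium ion should esterify the hindered axial 6β-alcohol, the only free hydroxyl.

Step 20
Reactants: 24 (5S,6S,7S,10S,13E)-15-[(tert-butyldimethylsilyl)oxy]-7-[(triethylsilyl)oxy]labda-8,13-dien-6-yl 3-methylbutanoate
Product: 25 (5S,6S,7S,10S,13E)-7,15-dihydroxylabda-8,13-dien-6-yl 3-methylbutanoate (CNP0173680.1)
Conditions: HF·pyridine, pyridine, THF, 0 °C → rt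
Reagents that add atoms: none
Why: Buffered fluoride desilylation should remove both silyl ethers without ester cleavage; acyl migration is disfavoured by the trans-diaxial 6β,7α arrangement.

**Compound list**

1 | (S)-5-[(trityloxy)methyl]dihydrofuran-2(3H)-one | O=C1CC[C@@H](COC(c2ccccc2)(c2ccccc2)c2ccccc2)O1 | starting material
2 | (3R,5S)-3-methyl-5-[(trityloxy)methyl]dihydrofuran-2(3H)-one | O=C1[C@H](C)C[C@@H](COC(c2ccccc2)(c2ccccc2)c2ccccc2)O1 | intermediate
3 | (3R,5S)-5-(hydroxymethyl)-3-methyldihydrofuran-2(3H)-one | O=C1[C@H](C)C[C@@H](CO)O1 | intermediate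
4 | (2S,4R)-4-methyl-5-oxotetrahydrofuran-2-carbaldehyde | O=C1[C@H](C)C[C@@H](C=O)O1 | intermediate (not isolated)
5 | (E)-2-methyl-3-[(2S,4R)-4-methyl-5-oxotetrahydrofuran-2-yl]prop-2-enal | O=C1[C@H](C)C[C@@H](/C=C(\C)C=O)O1 | intermediate
6 | (3R,5S)-3-methyl-5-[(1E)-2-methylbuta-1,3-dien-1-yl]dihydrofuran-2(3H)-one | O=C1[C@H](C)C[C@@H](/C=C(\C)C=C)O1 | intermediate
7 | (2R,4S,5E)-4-hydroxy-N-methoxy-N,2,6-trimethylocta-5,7-dienamide | CON(C)C(=O)[C@H](C)C[C@H](O)/C=C(\C)C=C | intermediate
8 | (2R,4S,5E)-4-[(tert-butyldimethylsilyl)oxy]-N-methoxy-N,2,6-trimethylocta-5,7-dienamide | CON(C)C(=O)[C@H](C)C[C@H](O[Si](C)(C)C(C)(C)C)/C=C(\C)C=C | intermediate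
9 | (4R,6S,7E)-6-[(tert-butyldimethylsilyl)oxy]-2,4,8-trimethyldeca-1,7,9-trien-3-one | C=C(C)C(=O)[C@H](C)C[C@H](O[Si](C)(C)C(C)(C)C)/C=C(\C)C=C | intermediate
10 | (2R,4S,4aS,8aS)-4-[(tert-butyldimethylsilyl)oxy]-2,5,8a-trimethyl-3,4,4a,7,8,8a-hexahydronaphthalen-1(2H)-one | C[C@]12CCC=C(C)[C@@H]1[C@@H](O[Si](C)(C)C(C)(C)C)C[C@@H](C)C2=O | intermediate
11 | N'-alkyl octane-1-sulfonohydrazide at the C4 methylene (mixture of C4 epimers) | C[C@]12CCCC(C)(CNNS(=O)(=O)CCCCCCCC)[C@@H]1[C@@H](O[Si](C)(C)C(C)(C)C)C[C@@H](C)C2=O | intermediate (not isolated)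
12 | (2R,4S,4aS,8aS)-4-[(tert-butyldimethylsilyl)oxy]-2,5,5,8a-tetramethyloctahydronaphthalen-1(2H)-one | C[C@]12CCCC(C)(C)[C@@H]1[C@@H](O[Si](C)(C)C(C)(C)C)C[C@@H](C)C2=O | intermediate
13 | (4S,4aS,8aS)-4-[(tert-butyldimethylsilyl)oxy]-2,5,5,8a-tetramethyl-3,4,4a,5,6,7,8,8a-octahydronaphthalen-1-yl trifluoromethanesulfonate | C[C@]12CCCC(C)(C)[C@@H]1[C@@H](O[Si](C)(C)C(C)(C)C)CC(C)=C2OS(=O)(=O)C(F)(F)F | intermediate
14 | (4S,4aS,8aS)-4-hydroxy-2,5,5,8a-tetramethyl-3,4,4a,5,6,7,8,8a-octahydronaphthalen-1-yl trifluoromethanesulfonate | C[C@]12CCCC(C)(C)[C@@H]1[C@@H](O)CC(C)=C2OS(=O)(=O)C(F)(F)F | intermediate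
15 | (E)-3-methylpent-2-en-4-yn-1-ol | OC/C=C(\C)C#C | starting material
16 | (E)-tert-butyldimethyl[(3-methylpent-2-en-4-yn-1-yl)oxy]silane | CC(C)(C)[Si](C)(C)OC/C=C(\C)C#C | intermediate
17 | (E)-tert-butyldimethyl[(3-methylpenta-2,4-dien-1-yl)oxy]silane | CC(C)(C)[Si](C)(C)OC/C=C(\C)C=C | intermediate
18 | 9-[(3E)-5-[(tert-butyldimethylsilyl)oxy]-3-methylpent-3-en-1-yl]-9-borabicyclo[3.3.1]nonane | CC(C)(C)[Si](C)(C)OC/C=C(\C)CCB1C2CCCC1CCC2 | intermediate (not isolated)
19 | (5S,6S,10S,13E)-15-[(tert-butyldimethylsilyl)oxy]labda-8,13-dien-6-ol | C[C@]12CCCC(C)(C)[C@@H]1[C@@H](O)CC(C)=C2CC/C(C)=C/CO[Si](C)(C)C(C)(C)C | intermediate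
20 | (5S,10S,13E)-15-[(tert-butyldimethylsilyl)oxy]labda-8,13-dien-6-one | C[C@]12CCCC(C)(C)[C@@H]1C(=O)CC(C)=C2CC/C(C)=C/CO[Si](C)(C)C(C)(C)C | intermediate
21 | (5S,7S,10S,13E)-15-[(tert-butyldimethylsilyl)oxy]-7-hydroxylabda-8,13-dien-6-one | C[C@]12CCCC(C)(C)[C@@H]1C(=O)[C@@H](O)C(C)=C2CC/C(C)=C/CO[Si](C)(C)C(C)(C)C | intermediate
22 | (5S,7S,10S,13E)-15-[(tert-butyldimethylsilyl)oxy]-7-[(triethylsilyl)oxy]labda-8,13-dien-6-one | C[C@]12CCCC(C)(C)[C@@H]1C(=O)[C@@H](O[Si](CC)(CC)CC)C(C)=C2CC/C(C)=C/CO[Si](C)(C)C(C)(C)C | intermediate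
23 | (5S,6S,7S,10S,13E)-15-[(tert-butyldimethylsilyl)oxy]-7-[(triethylsilyl)oxy]labda-8,13-dien-6-ol | C[C@]12CCCC(C)(C)[C@@H]1[C@H](O)[C@@H](O[Si](CC)(CC)CC)C(C)=C2CC/C(C)=C/CO[Si](C)(C)C(C)(C)C | intermediate
24 | (5S,6S,7S,10S,13E)-15-[(tert-butyldimethylsilyl)oxy]-7-[(triethylsilyl)oxy]labda-8,13-dien-6-yl 3-methylbutanoate | C[C@]12CCCC(C)(C)[C@@H]1[C@H](OC(=O)CC(C)C)[C@@H](O[Si](CC)(CC)CC)C(C)=C2CC/C(C)=C/CO[Si](C)(C)C(C)(C)C | intermediate
25 | (5S,6S,7S,10S,13E)-7,15-dihydroxylabda-8,13-dien-6-yl 3-methylbutanoate (CNP0173680.1) | CC1=C(CC/C(C)=C/CO)[C@@]2(C)CCCC(C)(C)[C@@H]2[C@H](OC(=O)CC(C)C)[C@H]1O | target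

**Totals.** 20 steps in all; the longest linear sequence is 18 steps (steps 1–11 and 14–20), with the two-step side-chain branch (steps 12–13) joining at step 14.

**Steps most likely to fail**

Step 9 (hydromethylation). The hindered tertiary C4 radical next to C5 may be quenched by a second hydrogen-atom transfer (net hydrogenation) or may disproportionate faster than it adds to the hydrazone, so the second methyl group would not be delivered. The fallback sets out from 10 and comes back at 12. Simmons–Smith cyclopropanation of the C3=C4 alkene (Et2Zn, CH2I2, CH2Cl2, 0 °C → rt) should give the 3α,4α-methano ketone F1 (either face would serve). Hydrogenolysis (H2, PtO2, AcOH) should then cleave the less substituted C3–CH2 cyclopropane bond, so the methylene carbon becomes the second C4 methyl of 12.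

Step 14 (B-alkyl Suzuki coupling). Transmetalation of the alkylborate to the vinylpalladium species flanked by quaternary C10 may be slow, so the triflate would be lost to hydrolysis or reduction. The fallback sets out from 18 and comes back at 19. Iodinolysis of the borane (I2, NaOMe, THF/MeOH, 0 °C) should give (E)-tert-butyl[(5-iodo-3-methylpent-2-en-1-yl)oxy]dimethylsilane F2. Zinc insertion (Zn dust, LiCl, THF) should convert it into the alkylzinc iodide F3. Base-free Negishi coupling of F3 (in excess, to absorb the free hydroxyl) with 14 (Pd(OAc)2/CPhos, THF, rt → 50 °C) forms the same C9–C11 bond.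

Step 16 (enolate hydroxylation). Oxygen may be transferred to the γ-carbon (C9) or from the β-face, the dienolate may be captured by the sulfonimine released from the oxidant, and base may shift the C8=C9 bond into conjugation. The fallback sets out from 20 and comes back at 22, by-passing 21. Soft enolisation (TESOTf, Et3N, CH2Cl2, −78 → 0 °C) should give the 6-(triethylsilyloxy)-6,8-diene F4. Rubottom oxidation with dimethyldioxirane (acetone/CH2Cl2, −78 °C) should epoxidise the electron-rich C6=C7 bond from the α-face, and 1,4-silyl migration then delivers 22 directly.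

**Further compounds**

F1 | step 9 | 3α,4α-methano (cyclopropane) derivative of ketone 10 | C[C@]12CC[C@H]3C[C@@]3(C)[C@@H]1[C@@H](O[Si](C)(C)C(C)(C)C)C[C@@H](C)C2=O
F2 | step 14 | (E)-tert-butyl[(5-iodo-3-methylpent-2-en-1-yl)oxy]dimethylsilane | CC(C)(C)[Si](C)(C)OC/C=C(\C)CCI
F3 | step 14 | [(3E)-5-[(tert-butyldimethylsilyl)oxy]-3-methylpent-3-en-1-yl]zinc iodide | CC(C)(C)[Si](C)(C)OC/C=C(\C)CC[Zn]I
F4 | step 16 | (5S,10S,13E)-15-[(tert-butyldimethylsilyl)oxy]-6-[(triethylsilyl)oxy]labda-6,8,13-triene | C[C@]12CCCC(C)(C)[C@@H]1C(O[Si](CC)(CC)CC)=CC(C)=C2CC/C(C)=C/CO[Si](C)(C)C(C)(C)C
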